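## Analysis of the target

Compound 29 is a labdane: a trans-fused decalin (ring A = C1–C5 and C10, with the gem-dimethyl carbon C4; ring B = C5–C10) carrying the angular methyl C20 on C10, an exocyclic methylene C8=C17 and, on C9, a side chain made of the acetoxy carbon C11, the methylene C12 and an α-substituted butenolide (C13–C16, carbonyl C16). It has four stereocentres, 5S, 9S, 10S and 11R. H-5 and H-9 are α and anti to the β-methyl C20, and the side chain on C9 is equatorial. C11 lies outside the ring, so its configuration cannot easily be relayed from the decalin. The exocyclic methylene migrates into the ring under acid. The C11 acetate is β to C12, whose protons are vinylogously acidic through the butenolide, so base invites elimination, and a free C11 hydroxyl next to the lactone could translactonise. The main difficulty is the C9–C10 bond, which joins a quaternary carbon to a tertiary carbon bearing a branched, oxygenated chain, together with the absolute configuration at C11. The strategy reads ring A, with C20, one C4 methyl and a temporary oxygen on C3, as a 2,4-dimethylphenol: C3 is the phenol carbon, C4 the ortho carbon with its methyl, C5 the meta carbon holding the C6–C7 tether, and C10 the methyl-bearing para carbon. If C10 attacks C9 of an allyl unit C17–C8–C9, the quaternary centre, the C9 stereocentre, ring B and the exocyclic alkene arise in one bond formation from a flat arene, and the dienone left behind gives access to the second C4 methyl, H-5 and removal of the C3 oxygen.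

## Retrosynthetic reasoning

**C12–C13.** The butenolide is cut from the chain between C12 and C13, giving the β-acetoxy iodide 27 and the bromobutenolide 28. This cut lets the base-sensitive lactone and the acetate meet only in the last step, under neutral reductive conditions, and 28 already has C13–C16 in the final oxidation state. The forward reaction, a nickel-catalysed cross-electrophile coupling, must join a primary radical at C12 to the alkenyl carbon C13 without losing the neighbouring acetate.

**C11–O and C12–I.** Iodide 27 goes back through iodohydrin 26 to diol 25. The primary and secondary hydroxyls are distinguished by sterics and C11 is untouched. Diol 25 is the unmasked form of acetonide 23; one acid treatment removes both the silicon on C17 and the acetonide, by way of 24.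

**C3=O, C4–CH3, C5–H.** Ring A of 23 is traced to ketone 21 (removal of the C3 oxygen), then to enone 19 (reductive methylation adds the second C4 methyl and H-5, with the trans fusion dictated by the C10 methyl), then to the cross-conjugated dienone 18 (conjugate reduction of C1=C2). No skeletal bond is cut; the gain is that every sp3 centre of ring A derives from a dienone, hence from an arene.

**C9–C10 (key disconnection).** Dienone 18 is opened between C9 and C10 to phenol 17, in which C9 is an allylic carbonate carbon. This cut removes ring B, the quaternary centre and the C9 stereocentre at once. Two features of 17 are dictated by the forward reaction: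
- The tether ends on the central allyl carbon C8, so C9 and C17 are equally far from C10 and either would close a six-membered ring. An unbiased palladium allyl would be attacked at the unhindered CH2 terminus. C17 therefore carries a trimethylsilyl group, which steers attack to the remote terminus and is removed later with acid.
- The leaving group sits on C9 itself with defined configuration (9R), so the double inversion of palladium catalysis transfers the C9 configuration into 18 with net retention, rather than leaving it to a catalyst.

**Phenol O–Si and C9–O.** 17 comes from silyl ether 16 and that from alcohol 15. The net-retention argument requires the 9,11-syn relation of 15. Direct addition to an α-alkoxy aldehyde would give mainly the anti epimer, so 15 is reached from ketone 14 by Felkin–Anh reduction, and 14 by oxidation of the epimer mixture 13.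

**C8–C9.** 13 is cut between C8 and C9 into silylalkyne 9 and aldehyde 10. The chiral-pool aldehyde supplies C9, C11 and C12 with the C11 oxygen stereocentre in place. The titanium–alkyne complex 11 adds aldehydes at the carbon remote from silicon, so the silyl group that later steers the palladium step also fixes the regiochemistry here and ends on C17, cis to C7.

**C5–C6.** 9 is cut at the aryl carbon into bromide 6 and zinc reagent 8, made from bromide 7. The position between two methyl groups is reached more reliably by cross-coupling than by electrophilic substitution.

**Aryl C–O.** 6 is the silyl ether of phenol 5, whose oxygen is introduced through iodide 2, made by iodination of 1 at its only activated, unhindered position.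

## Alternatives that were turned down

**Alternative 1: lactone-enolate Claisen ring contraction.**
- Disconnection: the C8–C9 bond of ring B, leading to the δ-lactone A2, in which the C11 carboxyl is tied to an oxygen on C6 and C6 carries the C7=C8–C17 propenyl unit.
- Forward key step: the silyl ketene acetal of A2 (C9=C11) rearranges [3,3] through a boat transition state, forming C8–C9 and giving acid A1 with a C6=C7 alkene.
- For: the rearrangement is well precedented and its C8/C9 outcome is predictable.
- Against: A2 already needs C5, the quaternary C10 and C6 as stereocentres, so the hard centre is only moved to an earlier stage. The C8 stereocentre of A1 is destroyed when the C17 silyl ether is turned into the methylene. C6=C7 must be hydrogenated. C11 arrives as an acid and must be reduced and extended by C12 with a new, substrate-controlled stereocentre next to hindered C9.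
- Comparison: it is stronger on precedent for the key step. The chosen route instead needs no stereocentre in the ring A precursor, takes C11 from the chiral pool and delivers the C8=C17 bond in the correct position.

**Alternative 2: auxiliary-controlled intramolecular Diels–Alder reaction.**
- Disconnection: C5–C10 and C8–C9 together, leading to the acyclic triene A4.
- Forward key step: under a dialkylaluminium chloride, the (E)-C9=C10 N-acyloxazolidinone adds to the 1-silyloxydiene and gives imide A3, closing rings A and B.
- For: it forms the most rings, bonds and stereocentres per step, gives absolute control from the auxiliary, and A4 is easy to assemble.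
- Against: a β,β-disubstituted dienophile that must form quaternary C10 is sluggish, and the Lewis acid can attack the silyl dienol ether instead. The diene terminus C5 is neopentyl. The trans fusion depends on an endo/exo preference that is not assured. After the cycloaddition, C8–O must be oxidised and methylenated next to a C9 that is then doubly activated and epimerisable, C6=C7 hydrogenated, and the imide converted into the C11 carbinol with C12 and a new stereocentre.
- Comparison: it is stronger in skeletal convergence. The chosen route needs less repair after ring formation, because the methylene and the C11 oxygen stereocentre are already present.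

**Alternative 3: carbonylative three-component coupling, then photochemical deconjugation.**
- Disconnection: C9–C11 and C11–C12 around a C11 carbonyl.
- Forward key step: a zerovalent palladium catalyst joins enol triflate A6, carbon monoxide A8 and furylmethylzinc reagent A7 to give the tetrasubstituted enone A5. Photodeconjugation, ketone reduction, acetylation and silicon-directed furan oxidation would follow.
- For: it is highly convergent, the whole side chain arrives in one step, and A6 could come from chiral-pool decalins, so this is probably the shortest route.
- Against: C9 would be set by kinetic protonation of a photodienol, with competing hydrogen abstraction from C7, and C11 by reduction of a hindered β,γ-unsaturated ketone that can reconjugate. The furan oxidation must spare the exocyclic alkene. CO insertion at a tetrasubstituted alkenylpalladium competes with direct coupling.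
- Comparison: it is stronger in step economy and in proven coupling chemistry. The chosen route takes C11 from the chiral pool and sets C9 by a stereospecific substitution rather than by two kinetically controlled events.

Key step: step 10

Remark: labdane numbering is used for all intermediates (C3 = phenol or ketone carbon, C10 = para carbon with methyl C20, C17 = silyl-bearing alkene carbon); α/β refer to the usual drawing with C20 β.

Remark: 1, 7, 10 and 28 are taken as purchased materials; 10 is distilled just before use because it oligomerises and racemises on storage.

Step 1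
Reactants: 1 2-bromo-1,3-dimethylbenzene
Product: 2 2-bromo-4-iodo-1,3-dimethylbenzene
Conditions: NIS (1.0 equiv), TFA, MeCN, rt
Reagents that add atoms: N-iodosuccinimide, O=C1CCC(=O)N1I
Why: Electrophilic aromatic iodination; C4 is ortho to one methyl and para to the other, whereas C5 is meta to both, so one regioisomer should form.

Step 2
Reactants: 2 2-bromo-4-iodo-1,3-dimethylbenzene
Product: 5 3-bromo-2,4-dimethylphenol, via arylmagnesium chloride 3 (not isolated), via aryl dimethyl boronate 4 (not isolated)
Conditions: i-PrMgCl·LiCl, THF, −20 °C; B(OMe)3, −20 °C → rt; H2O2, NaOH aq., 0 °C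
Reagents that add atoms: hydrogen peroxide, OO
Why: Iodine–magnesium exchange is far faster at the aryl iodide than at the doubly ortho-substituted bromide; borylation and peroxide oxidation (1,2-aryl shift from boron to oxygen) then give the phenol.

Step 3
Reactants: 5 3-bromo-2,4-dimethylphenol
Product: 6 (3-bromo-2,4-dimethylphenoxy)(tert-butyl)dimethylsilane
Conditions: TBSCl, imidazole, DMF, rt
Reagents that add atoms: tert-butyldimethylsilyl chloride, CC(C)(C)[Si](C)(C)Cl
Why: Silyl ether formation; the aryl silyl ether masks the acidic OH through the organometallic steps and is removed later with fluoride.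

Step 4
Reactants: 6 (3-bromo-2,4-dimethylphenoxy)(tert-butyl)dimethylsilane; 7 (4-bromobut-1-yn-1-yl)trimethylsilane
Product: 9 tert-butyl{2,4-dimethyl-3-[4-(trimethylsilyl)but-3-yn-1-yl]phenoxy}dimethylsilane, via alkylzinc bromide 8 (not isolated)
Conditions: 7, Zn, LiCl, THF, 50 °C; then 6, Pd(OAc)2 (2 mol%), SPhos (4 mol%), THF, 60 °C
Reagents that add atoms: none
Why: Negishi coupling; LiCl-assisted zinc insertion into the primary bromide, then a dialkylbiarylphosphine palladium catalyst that tolerates the two ortho methyl groups; the silylalkyne is inert.

Step 5
Reactants: 9 tert-butyl{2,4-dimethyl-3-[4-(trimethylsilyl)but-3-yn-1-yl]phenoxy}dimethylsilane; 10 (R)-2,2-dimethyl-1,3-dioxolane-4-carbaldehyde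
Product: 13 (E)-vinylsilane allylic alcohol as a mixture of C9 epimers, via titanium alkyne complex 11 (not isolated), via oxatitanacyclopentene 12 (not isolated)
Conditions: Ti(O-i-Pr)4, i-PrMgCl (2 equiv), Et2O, −78 → −50 °C; then 10, −78 → −40 °C; H2O
Reagents that add atoms: none
Why: Alkyne–titanium coupling (Sato–Urabe): the divalent titanium propene complex exchanges to titanacyclopropene 11 and the aldehyde inserts into the Ti–C bond remote from silicon, forming C8–C9; hydrolysis of 12 puts H on C17 cis to C9 and leaves silicon cis to C7. C9 forms as an epimer mixture (Felkin–Anh addition should favour 9,11-anti); both epimers are carried on because step 6 erases C9.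

Step 6
Reactants: 13 (E)-vinylsilane allylic alcohol as a mixture of C9 epimers
Product: 14 (E)-β-silyl enone with the C9 ketone
Conditions: Dess–Martin periodinane, NaHCO3, CH2Cl2, 0 °C → rt
Reagents that add atoms: none
Why: Dess–Martin oxidation under buffered, non-epimerising conditions converges both C9 epimers; silyl ether, vinylsilane and acetonide are inert.

Step 7
Reactants: 14 (E)-β-silyl enone with the C9 ketone
Product: 15 (9R)-allylic alcohol with 9,11-syn oxygens
Conditions: LiBH(s-Bu)3, THF, −78 °C
Reagents that add atoms: none
Why: Felkin–Anh-controlled 1,2-reduction: the bulky, non-chelating borohydride attacks the ketone anti to the C11–O bond and should give the 9,11-syn (9R) alcohol; acyclic enones of this kind are reduced at the carbonyl, and the β-silyl and α-alkyl groups hinder conjugate attack.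

Step 8
Reactants: 15 (9R)-allylic alcohol with 9,11-syn oxygens
Product: 16 (9R)-allylic methyl carbonate as aryl silyl ether
Conditions: ClCO2Me, pyridine, DMAP (cat.), CH2Cl2, 0 °C → rt
Reagents that add atoms: methyl chloroformate, COC(Cl)=O
Why: Acylation of the secondary alcohol to the methyl carbonate, the leaving group that releases methoxide as internal base in step 10; C9 is not touched.

Step 9
Reactants: 16 (9R)-allylic methyl carbonate as aryl silyl ether
Product: 17 free phenol with the (9R)-allylic methyl carbonate and C17 trimethylsilyl group
Conditions: Bu4NF, AcOH, THF, 0 °C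
Reagents that add atoms: none
Why: Fluoride cleaves the aryl silyl ether selectively; acetic acid buffers the phenoxide so the carbonate is not transferred, and the vinyl C–Si bond is inert to fluoride.

Step 10
Reactants: 17 free phenol with the (9R)-allylic methyl carbonate and C17 trimethylsilyl group
Product: 18 bicyclic cross-conjugated dienone (C3=O; C1=C2; C4=C5) with C10 methyl β and H-9 α and (E)-C8=C17H(SiMe3) and the dioxolane on C9
Conditions: Pd2(dba)3·CHCl3 (5 mol%), dppe (12 mol%), THF (0.01 M), 50 °C
Reagents that add atoms: none
Why: Proposed new method: zerovalent palladium ionises the C9 carbonate anti to the leaving group to a 1-silyl-2-alkyl π-allyl complex of divalent palladium, CO2 is lost, the methoxide released deprotonates the phenol, and the para carbon C10 attacks the allyl from the face opposite the metal; the closest known reaction type is the palladium-catalysed intramolecular ipso-Friedel–Crafts allylic alkylation of phenols to spirocyclohexadienones, together with asymmetric allylic dearomatisation of naphthols. Ring B closes in a six-membered mode in which C8 and C9 become ring atoms and C8=C17 stays exocyclic (an Ar2-6 closure seen from the arene); because the tether sits on the central allyl carbon, attack at C17 would also close a six-membered ring, so ring size does not discriminate. The trimethylsilyl group on C17 should decide, since silyl-substituted π-allylpalladium complexes are attacked at the terminus remote from silicon on steric and electronic grounds. C9 is set by the substrate: ionisation and attack both proceed with inversion, so C10 replaces the (9R) carbonate oxygen with net retention. C10 follows from a chair-like transition state in which C11, lying trans to C7 on the allyl (the conformer free of 1,2-allylic strain), becomes equatorial, which places the C10 methyl anti to H-9. Para attack is expected over ortho attack at C4 because the para carbon has the larger HOMO coefficient and is not flanked by the solvated oxygen, and O-alkylation would need an eight-membered ring; the para/ortho preference is not secured by the substrate. Because C10 bears a methyl group the ring cannot rearomatise.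

Step 11
Reactants: 18 bicyclic cross-conjugated dienone
Product: 19 Δ4-3-ketone (C3=O; C4=C5) with the vinylsilane and dioxolane unchanged
Conditions: [(Ph3P)CuH]6, H2O, toluene/THF, rt
Reagents that add atoms: none
Why: Copper hydride conjugate reduction: hydride adds to C1 of the disubstituted C1=C2 bond, whereas the tetrasubstituted C4=C5 bond and the isolated vinylsilane do not react; protonation of the copper enolate gives the Δ4-3-ketone.

Step 12
Reactants: 19 Δ4-3-ketone
Product: 21 trans-fused 4,4-dimethyl-3-ketone with H-5 α, via lithium enolate 20 (not isolated)
Conditions: Li, NH3/THF, t-BuOH (1 equiv), −78 → −33 °C; then MeI, −78 → −33 °C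
Reagents that add atoms: iodomethane, CI
Why: Stork reductive alkylation: two-electron reduction of the enone, axial protonation at C5 anti to the C10 methyl (trans fusion, H-5 α), then methylation of the regiodefined lithium enolate 20 at C4 to complete the gem-dimethyl group.

Step 13
Reactants: 21 trans-fused 4,4-dimethyl-3-ketone
Product: 23 deoxygenated trans-decalin with (E)-C8=C17H(SiMe3) and the dioxolane on C9, via hydrazone 22 (not isolated)
Conditions: N2H4·H2O, KOH, diethylene glycol, 130 → 210 °C
Reagents that add atoms: none
Why: Wolff–Kishner reduction (Huang–Minlon conditions), the standard deoxygenation of hindered 4,4-dimethyl-3-ketones of terpenoids; acetonide and vinylsilane are base-stable, and loss of silicon here would only anticipate step 14.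

Step 14
Reactants: 23 deoxygenated trans-decalin with the vinylsilane and dioxolane
Product: 25 labdane-type 11,12-diol with exocyclic C8=C17 methylene, via desilylated acetonide 24 (not isolated)
Conditions: TFA (3 equiv), CH2Cl2, −20 °C; then H2O, THF, rt
Reagents that add atoms: none
Why: Protodesilylation of the vinylsilane: ipso protonation at C17 gives the tertiary β-silyl cation at C8, which loses silicon so that the double bond stays at C8=C17; aqueous acid then hydrolyses the terminal acetonide. No stereocentre is affected.

Step 15
Reactants: 25 labdane-type 11,12-diol
Product: 26 C12 iodide with free C11 hydroxyl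
Conditions: I2, PPh3, imidazole, THF, 0 °C
Reagents that add atoms: iodine, II
Why: Appel-type iodination (Garegg–Samuelsson conditions) is selective for the primary hydroxyl of a 1,2-diol at low temperature; C11 keeps its configuration.

Step 16
Reactants: 26 C12 iodide with free C11 hydroxyl
Product: 27 C11 acetate C12 iodide
Conditions: Ac2O, pyridine, DMAP (cat.), CH2Cl2, 0 °C
Reagents that add atoms: acetic anhydride, CC(=O)OC(C)=O
Why: Standard acylation of the secondary alcohol, faster than epoxide closure of the iodohydrin under these weakly basic conditions; retention at C11.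

Step 17
Reactants: 27 C11 acetate C12 iodide; 28 3-bromofuran-2(5H)-one
Product: 29 CNP0182424.2
Conditions: 28 (2 equiv), NiBr2(dme) (10 mol%), 4,4′-di-tert-butyl-2,2′-bipyridine (12 mol%), Mn, NaI, DMA, rt
Reagents that add atoms: none
Why: Nickel-catalysed reductive cross-electrophile coupling of an alkyl iodide with an alkenyl bromide: zerovalent nickel adds the electron-poor alkenyl bromide, the C12 radical formed by halogen abstraction is captured, and reductive elimination forms C12–C13; Mn is the terminal reductant because it does not insert into the β-acetoxy iodide. No stereocentre is touched, and the neutral conditions spare acetate, butenolide and the exocyclic alkene.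

**Compound list**

1 | 2-bromo-1,3-dimethylbenzene | Cc1cccc(C)c1Br | starting material
2 | 2-bromo-4-iodo-1,3-dimethylbenzene | Cc1ccc(I)c(C)c1Br | intermediate
3 | (3-bromo-2,4-dimethylphenyl)magnesium chloride (not isolated) | Cc1ccc([Mg]Cl)c(C)c1Br | intermediate
4 | dimethyl (3-bromo-2,4-dimethylphenyl)boronate (not isolated) | COB(OC)c1ccc(C)c(Br)c1C | intermediate
5 | 3-bromo-2,4-dimethylphenol | Cc1ccc(O)c(C)c1Br | intermediate
6 | (3-bromo-2,4-dimethylphenoxy)(tert-butyl)dimethylsilane | Cc1ccc(O[Si](C)(C)C(C)(C)C)c(C)c1Br | intermediate
7 | (4-bromobut-1-yn-1-yl)trimethylsilane | C[Si](C)(C)C#CCCBr | starting material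
8 | [4-(trimethylsilyl)but-3-yn-1-yl]zinc bromide (not isolated) | C[Si](C)(C)C#CCC[Zn]Br | intermediate
9 | tert-butyl{2,4-dimethyl-3-[4-(trimethylsilyl)but-3-yn-1-yl]phenoxy}dimethylsilane | Cc1ccc(O[Si](C)(C)C(C)(C)C)c(C)c1CCC#C[Si](C)(C)C | intermediate
10 | (R)-2,2-dimethyl-1,3-dioxolane-4-carbaldehyde | O=C[C@H]1COC(C)(C)O1 | starting material
11 | diisopropoxytitanacyclopropene of 9 (not isolated) | CC(C)O[Ti]1(OC(C)C)C(CCc2c(C)ccc(O[Si](C)(C)C(C)(C)C)c2C)=C1[Si](C)(C)C | intermediate
12 | oxatitanacyclopentene from insertion of 10 into 11 (not isolated) | CC(C)O[Ti]1(OC(C)C)OC([C@H]2COC(C)(C)O2)C(CCc2c(C)ccc(O[Si](C)(C)C(C)(C)C)c2C)=C1[Si](C)(C)C | intermediate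
13 | (E)-2-{2-[3-(tert-butyldimethylsilyloxy)-2,6-dimethylphenyl]ethyl}-1-[(4R)-2,2-dimethyl-1,3-dioxolan-4-yl]-3-(trimethylsilyl)prop-2-en-1-ol, both epimers at the carbinol carbon C9 | Cc1ccc(O[Si](C)(C)C(C)(C)C)c(C)c1CC/C(=C\[Si](C)(C)C)C(O)[C@H]1COC(C)(C)O1 | intermediate
14 | (E)-2-{2-[3-(tert-butyldimethylsilyloxy)-2,6-dimethylphenyl]ethyl}-1-[(4R)-2,2-dimethyl-1,3-dioxolan-4-yl]-3-(trimethylsilyl)prop-2-en-1-one | Cc1ccc(O[Si](C)(C)C(C)(C)C)c(C)c1CC/C(=C\[Si](C)(C)C)C(=O)[C@H]1COC(C)(C)O1 | intermediate
15 | (1R,E)-alcohol of 14 (9R; C9 and C11 oxygens syn) | Cc1ccc(O[Si](C)(C)C(C)(C)C)c(C)c1CC/C(=C\[Si](C)(C)C)[C@@H](O)[C@H]1COC(C)(C)O1 | intermediate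
16 | methyl carbonate of 15 | Cc1ccc(O[Si](C)(C)C(C)(C)C)c(C)c1CC/C(=C\[Si](C)(C)C)[C@@H](OC(=O)OC)[C@H]1COC(C)(C)O1 | intermediate
17 | (1R,E)-1-[(4R)-2,2-dimethyl-1,3-dioxolan-4-yl]-2-[2-(3-hydroxy-2,6-dimethylphenyl)ethyl]-3-(trimethylsilyl)prop-2-en-1-yl methyl carbonate | Cc1ccc(O)c(C)c1CC/C(=C\[Si](C)(C)C)[C@@H](OC(=O)OC)[C@H]1COC(C)(C)O1 | intermediate
18 | 4,10-dimethyl bicyclic 1,4-dien-3-one with (E)-C8=C17H(SiMe3) and the dioxolane on C9; C9, C10, C11 arranged as in 29 | O=C1C=C[C@@]2(C)C(=C1C)CC/C(=C\[Si](C)(C)C)[C@@H]2[C@H]1COC(C)(C)O1 | intermediate
19 | 1,2-dihydro derivative of 18 (Δ4-3-ketone) | O=C1CC[C@@]2(C)C(=C1C)CC/C(=C\[Si](C)(C)C)[C@@H]2[C@H]1COC(C)(C)O1 | intermediate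
20 | lithium C3 enolate (C3=C4) with H-5 α (not isolated) | C[Si](C)(C)/C=C1\CC[C@H]2C(C)=C(O[Li])CC[C@]2(C)[C@H]1[C@H]1COC(C)(C)O1 | intermediate
21 | trans-fused 4,4,10-trimethyl-3-ketone with (E)-C8=C17H(SiMe3) and the dioxolane on C9 | C[Si](C)(C)/C=C1\CC[C@H]2C(C)(C)C(=O)CC[C@]2(C)[C@H]1[C@H]1COC(C)(C)O1 | intermediate
22 | C3 hydrazone of 21 (not isolated) | C[Si](C)(C)/C=C1\CC[C@H]2C(C)(C)C(=NN)CC[C@]2(C)[C@H]1[C@H]1COC(C)(C)O1 | intermediate
23 | 3-deoxo derivative of 21 | C[Si](C)(C)/C=C1\CC[C@H]2C(C)(C)CCC[C@]2(C)[C@H]1[C@H]1COC(C)(C)O1 | intermediate
24 | 11,12-O-isopropylidene derivative of diol 25 (not isolated) | C=C1CC[C@H]2C(C)(C)CCC[C@]2(C)[C@H]1[C@H]1COC(C)(C)O1 | intermediate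
25 | 13,14,15,16-tetranorlabd-8(17)-ene-11,12-diol, C5, C9, C10, C11 arranged as in 29 | C=C1CC[C@H]2C(C)(C)CCC[C@]2(C)[C@H]1[C@H](O)CO | intermediate
26 | 12-iodo-11-ol derived from 25 | C=C1CC[C@H]2C(C)(C)CCC[C@]2(C)[C@H]1[C@H](O)CI | intermediate
27 | 11-acetate of 26 | C=C1CC[C@H]2C(C)(C)CCC[C@]2(C)[C@H]1[C@@H](CI)OC(C)=O | intermediate
28 | 3-bromofuran-2(5H)-one | O=C1OCC=C1Br | starting material
29 | CNP0182424.2, (5S,9S,10S,11R)-11-acetoxylabda-8(17),13-dien-16,15-olide | C=C1CC[C@H]2C(C)(C)CCC[C@]2(C)[C@H]1[C@@H](CC1=CCOC1=O)OC(C)=O | target

**Totals.** 17 steps; the longest linear sequence is 17 steps (1 → 29). Compounds 7, 10 and 28 enter as purchased materials.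

**Least certain steps**

**Step 10 (key step, new reaction type).**
- What may go wrong: leakage of regiocontrol (attack through C17 despite the silyl group, or through the ortho carbon C4); slow ionisation of the hindered carbonate followed by β-hydride elimination from C7 to a diene; partial loss of stereospecificity if the palladium face is exchanged before ring closure. Either enantiomer of a chiral bisphosphine could be tried in place of dppe to reinforce the matched pathway, but that is only a change of conditions.
- Fallback (known reactions, reversed polarity): it sets out from 13 and comes back to the route at 24.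
  - Myers reductive allylic transposition of 13 (o-nitrobenzenesulfonylhydrazine, PPh3, diethyl azodicarboxylate) moves the double bond to C8=C9 and gives the allylsilane silyl ether F1.
  - Bu4NF/AcOH gives the allylsilane phenol F2.
  - Oxidation with PhI(OAc)2 in (CF3)2CHOH, an oxidative Hosomi–Sakurai-type dearomatisation, lets the γ-carbon C9 attack the para carbon of the phenoxonium ion and gives the silicon-free dienone F3. Only C9 can bond, because silicon leaves from C17.
  - [(Ph3P)CuH]6 then gives the enone F4, Li/NH3 followed by MeI the ketone F5, and Wolff–Kishner reduction gives 24, which is hydrolysed to 25 as in the second half of step 14.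
  - The price is that C9 and C10 would be controlled only by C11 and the chair-like transition state.

**Step 17 (nickel cross-electrophile coupling).**
- What may go wrong: β-elimination of acetate from an alkylnickel or alkylmanganese species; conjugate addition of the C12 radical to the butenolide; homocoupling of 28.
- Fallback: it sets out from 26 and 28 and comes back at 29.
  - K2CO3/MeOH closes 26 to the terminal epoxide F6 with retention at C11.
  - 28 is silylated (i-Pr3SiOTf, Et3N) to the 3-bromo-2-silyloxyfuran F7.
  - Bromine–lithium exchange (n-BuLi, −78 °C) and opening of F6 at C12 with BF3·OEt2 give the alcohol F8.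
  - Ac2O/pyridine gives the acetate F9, and HF·pyridine removes the silyl group to give 29.

**Step 7 (ketone reduction).**
- What may go wrong: poor facial selectivity (chelation competing with the Felkin–Anh mode) or conjugate reduction.
- Fallback: it sets out from the anti epimer contained in 13 and comes back at 15. Mitsunobu inversion with 4-nitrobenzoic acid (PPh3, diisopropyl azodicarboxylate) gives the inverted ester F10, and i-Bu2AlH at −78 °C cleaves it to 15.

**Step 14 (acidic protodesilylation and acetonide removal).**
- What may go wrong: acid-induced migration of the exocyclic double bond into the ring, or capture of the C8 cation by water or the liberated diol.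
- Fallback: it sets out from 23 and comes back at 25. Iododesilylation with N-iodosuccinimide in MeCN gives the vinyl iodide F11; Bu3SnH with Pd(PPh3)4 replaces iodine by hydrogen to give 24, now isolated; pyridinium p-toluenesulfonate in MeOH removes the acetonide to give 25.

## Further compounds

F1 | step 10 | allylsilane silyl ether, alkene geometry as formed | Cc1ccc(O[Si](C)(C)C(C)(C)C)c(C)c1CCC(C[Si](C)(C)C)=C[C@H]1COC(C)(C)O1
F2 | step 10 | allylsilane phenol | Cc1ccc(O)c(C)c1CCC(C[Si](C)(C)C)=C[C@H]1COC(C)(C)O1
F3 | step 10 | silicon-free bicyclic cross-conjugated dienone | O=C1C=C[C@@]2(C)C(=C1C)CCC(=C)[C@@H]2[C@H]1COC(C)(C)O1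
F4 | step 10 | silicon-free Δ4-3-ketone | O=C1CC[C@@]2(C)C(=C1C)CCC(=C)[C@@H]2[C@H]1COC(C)(C)O1
F5 | step 10 | silicon-free trans-fused 4,4-dimethyl-3-ketone | C=C1CC[C@H]2C(C)(C)C(=O)CC[C@]2(C)[C@H]1[C@H]1COC(C)(C)O1
F6 | step 17 | 11,12-epoxide | C=C1CC[C@H]2C(C)(C)CCC[C@]2(C)[C@H]1[C@H]1CO1
F7 | step 17 | 3-bromo-2-(triisopropylsilyloxy)furan | CC(C)[Si](Oc1occc1Br)(C(C)C)C(C)C
F8 | step 17 | C11 alcohol with 2-(triisopropylsilyloxy)furan-3-yl on C12 | C=C1CC[C@H]2C(C)(C)CCC[C@]2(C)[C@H]1[C@H](O)Cc1ccoc1O[Si](C(C)C)(C(C)C)C(C)C
F9 | step 17 | C11 acetate of F8 | C=C1CC[C@H]2C(C)(C)CCC[C@]2(C)[C@H]1[C@@H](Cc1ccoc1O[Si](C(C)C)(C(C)C)C(C)C)OC(C)=O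
F10 | step 7 | (9R) 4-nitrobenzoate of 15 | Cc1ccc(O[Si](C)(C)C(C)(C)C)c(C)c1CC/C(=C\[Si](C)(C)C)[C@@H](OC(=O)c1ccc(cc1)[N+]([O-])=O)[C@H]1COC(C)(C)O1
F11 | step 14 | C17 vinyl iodide acetonide | I/C=C1\CC[C@H]2C(C)(C)CCC[C@]2(C)[C@H]1[C@H]1COC(C)(C)O1
A1 | alternative 1 | octalin C11 acid with C17 silyl ether | OC(=O)[C@H]1[C@@H](CO[Si](C)(C)C(C)(C)C)C=C[C@H]2C(C)(C)CCC[C@]12C
A2 | alternative 1 | trans-fused δ-lactone with (E)-3-silyloxypropenyl on C6 | O=C1C[C@@]2(C)CCCC(C)(C)[C@@H]2[C@@H](/C=C/CO[Si](C)(C)C(C)(C)C)O1
A3 | alternative 2 | trans-fused octalin imide with C8 silyl ether | CC(C)(C)[Si](C)(C)O[C@H]1C=C[C@H]2C(C)(C)CCC[C@]2(C)[C@H]1C(=O)N1C(=O)OC[C@@H]1Cc1ccccc1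
A4 | alternative 2 | acyclic silyloxytriene N-acyloxazolidinone | CC(C)(C)[Si](C)(C)O/C=C/C=C/C(C)(C)CCC/C(C)=C/C(=O)N1C(=O)OC[C@@H]1Cc1ccccc1
A5 | alternative 3 | tetrasubstituted C8=C9 enone with furylmethyl ketone | CC1=C(C(=O)Cc2ccoc2[Si](C)(C)C)[C@@]2(C)CCCC(C)(C)[C@@H]2CC1
A6 | alternative 3 | C9 enol triflate | CC1=C(OS(=O)(=O)C(F)(F)F)[C@@]2(C)CCCC(C)(C)[C@@H]2CC1
A7 | alternative 3 | [2-(trimethylsilyl)furan-3-yl]methylzinc bromide | C[Si](C)(C)c1occc1C[Zn]Br
A8 | alternative 3 | carbon monoxide | [C-]#[O+]
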